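**Plan**

1. Numbering (3,7-dioxabicyclo[3.3.0]octane): C1 = carbinol bridgehead, C2 = ArCH next to it, O3, C4H2, C5 = CH bridgehead, C6 = second ArCH, O7, C8H2. Ring A = C1-C2-O3-C4-C5, ring B = C5-C6-O7-C8-C1.
2. Retrosynthesis cuts, in order: C6–O7 with C5–H (hydroalkoxylation of a C5=C6 arylidene by the C8 hydroxyl); C1–OH and C8–OH (dihydroxylation of a C1=C8 methylene); C1–C5 (enyne cycloisomerisation); C2–O3 (allylic etherification); aryl–alkyne (Sonogashira).
3. Forward: a cinnamyl carbonate and an arylpropargyl alcohol are joined at C2–O3, ring A is closed at C1–C5, the diol is installed, and ring B is closed last.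
4. Enabling feature: the 3,4-dimethoxyphenyl group on C6 makes C6 a stabilised benzylic radical and cation, and the C8 hydroxymethyl group on C1 sits on one face of ring A within reach of C6, so only the cis-fused five-membered ring can form.
5. Stereochemistry: C2 is set by the chiral iridium catalyst; C1 by osmylation anti to the C2 aryl group; C5 and C6 together in the key step by substrate control.

Key step: step 6

Remark: compound 4 is taken as a catalogue compound, and the geometry of the C5=C6 bond is erased in the key step, so either geometric isomer of the arylidene serves.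

**Step 1**
Reactants: 1 4-iodo-1,2-dimethoxybenzene; 2 prop-2-yn-1-ol
Product: 3 3-(3,4-dimethoxyphenyl)prop-2-yn-1-ol
Conditions: PdCl2(PPh3)2 (2 mol %), CuI (4 mol %), Et3N, THF, rt
Reagents that add atoms: none
Why: Sonogashira coupling of an aryl iodide with a terminal alkyne, in which the free hydroxyl is tolerated.

**Step 2**
Reactants: 4 (2E)-3-(3,4-dimethoxyphenyl)prop-2-en-1-ol
Product: 5 tert-butyl (2E)-3-(3,4-dimethoxyphenyl)prop-2-en-1-yl carbonate
Conditions: Boc2O, DMAP (10 mol %), CH2Cl2, 0 °C to rt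
Reagents that add atoms: di-tert-butyl dicarbonate, CC(C)(C)OC(=O)OC(=O)OC(C)(C)C
Why: DMAP-catalysed O-acylation gives the tert-butyl carbonate, a leaving group that ionises readily with iridium and releases only tert-butoxide, which should not compete as a nucleophile.

**Step 3**
Reactants: 5 tert-butyl (2E)-3-(3,4-dimethoxyphenyl)prop-2-en-1-yl carbonate; 3 3-(3,4-dimethoxyphenyl)prop-2-yn-1-ol
Product: 6 4-[(1R)-1-{[3-(3,4-dimethoxyphenyl)prop-2-yn-1-yl]oxy}prop-2-en-1-yl]-1,2-dimethoxybenzene
Conditions: [Ir(cod)Cl]2 (2 mol %), binaphthol-based N,N-bis(1-phenylethyl)phosphoramidite (4 mol %, the enantiomer that gives the R ether), K3PO4, THF, rt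
Reagents that add atoms: none
Why: Iridium-phosphoramidite-catalysed asymmetric allylic etherification, in which the alkoxide of 3 attacks the allyliridium intermediate at the aryl-bearing terminus (branched selectivity) and the chiral ligand fixes C2, the only stereocenter of the route set by a catalyst.

**Step 4**
Reactants: 6 4-[(1R)-1-{[3-(3,4-dimethoxyphenyl)prop-2-yn-1-yl]oxy}prop-2-en-1-yl]-1,2-dimethoxybenzene
Product: 7 (2S,4Z)-4-(3,4-dimethoxybenzylidene)-2-(3,4-dimethoxyphenyl)-3-methylenetetrahydrofuran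
Conditions: Pd(OAc)2 (5 mol %), PPh3 (10 mol %), toluene, 60 °C
Reagents that add atoms: none
Why: Palladium-catalysed 1,6-enyne cycloisomerisation (Alder-ene type): syn-hydropalladation of the alkyne with palladium on the carbon next to C4, 5-exo-trig carbopalladation of the vinyl group to make the C1–C5 bond of ring A, and beta-hydride elimination of the only beta-hydrogen (on C1) to give the C1=C8 methylene; the syn addition fixes the Z arylidene and C2 is not touched.

**Step 5**
Reactants: 7 (2S,4Z)-4-(3,4-dimethoxybenzylidene)-2-(3,4-dimethoxyphenyl)-3-methylenetetrahydrofuran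
Product: 8 (2S,3S,4E)-4-(3,4-dimethoxybenzylidene)-2-(3,4-dimethoxyphenyl)-3-(hydroxymethyl)tetrahydrofuran-3-ol
Conditions: OsO4 (2 mol %), NMO (1.1 equiv), acetone/H2O, 0 °C
Reagents that add atoms: N-methylmorpholine N-oxide, C[N+]1([O-])CCOCC1; water, O
Why: Catalytic osmium tetroxide syn-dihydroxylation should take the 1,1-disubstituted C1=C8 bond, the diene terminus remote from the aryl group whose oxidation leaves the styrene conjugated, and should add to the face anti to the adjacent C2 aryl group, which places the C1 hydroxyl trans to that aryl and sets C1 by substrate control.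

**Step 6**
Reactants: 8 (2S,3S,4E)-4-(3,4-dimethoxybenzylidene)-2-(3,4-dimethoxyphenyl)-3-(hydroxymethyl)tetrahydrofuran-3-ol
Product: 11 (1S,2S,5R,6S)-2,6-bis(3,4-dimethoxyphenyl)-3,7-dioxabicyclo[3.3.0]octan-1-ol, via benzylic radical 9 (not isolated), via benzylic cation 10 (not isolated)
Conditions: Co(salen) [N,N'-bis(3,5-di-tert-butylsalicylidene)-1,2-cyclohexanediamine complex of divalent cobalt] (5 mol %), N-fluoro-2,4,6-trimethylpyridinium tetrafluoroborate (1.2 equiv), PhSiH3 (1.2 equiv), PhCF3, 0 °C to rt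
Reagents that add atoms: none
Why: The divalent cobalt complex is oxidised by the N-fluoropyridinium salt and converted by the silane into a trivalent cobalt hydride, which transfers a hydrogen atom to C5 of the C5=C6 arylidene to give the 3,4-dimethoxybenzyl radical 9; this is oxidised by trivalent cobalt (radical-polar crossover) to the para-alkoxy-stabilised benzylic cation 10, which the C8 hydroxyl captures. The closest known reaction type is the cobalt-salen, Mukaiyama-type hydrogen-atom-transfer hydroalkoxylation of alkenols. Ring B closes in a 5-endo-trig sense with respect to the alkene, as capture of a cation by oxygen, and the tertiary C1 hydroxyl cannot compete because it would give an oxetane. C5 is set by hydrogen-atom delivery to the face of ring A that carries the C1 hydroxyl, anti to the C8 hydroxymethyl and C2 aryl groups, and the ring constraint corrects errors, since only the intermediate with C6 cis to C8 can close to the cis-fused bicycle while the other can only return to the alkene. C6 is set when the planar cation is attacked with its aryl group turned to the convex face, away from C4, which should give the exo aryl group. The step needs hydrogen-atom transfer to C5 and not to C6, which the benzylic stabilisation at C6 secures, and it must spare the C2 benzylic ether and the tertiary allylic alcohol, which the near-neutral, collidine-buffered medium secures.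

**Compound list**

1 | 4-iodo-1,2-dimethoxybenzene | COc1ccc(I)cc1OC | starting material
2 | prop-2-yn-1-ol | OCC#C | starting material
3 | 3-(3,4-dimethoxyphenyl)prop-2-yn-1-ol | COc1ccc(C#CCO)cc1OC | intermediate
4 | (2E)-3-(3,4-dimethoxyphenyl)prop-2-en-1-ol | COc1ccc(/C=C/CO)cc1OC | starting material
5 | tert-butyl (2E)-3-(3,4-dimethoxyphenyl)prop-2-en-1-yl carbonate | COc1ccc(/C=C/COC(=O)OC(C)(C)C)cc1OC | intermediate
6 | 4-[(1R)-1-{[3-(3,4-dimethoxyphenyl)prop-2-yn-1-yl]oxy}prop-2-en-1-yl]-1,2-dimethoxybenzene | COc1ccc(C#CCO[C@H](C=C)c2ccc(OC)c(OC)c2)cc1OC | intermediate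
7 | (2S,4Z)-4-(3,4-dimethoxybenzylidene)-2-(3,4-dimethoxyphenyl)-3-methylenetetrahydrofuran | COc1ccc(/C=C2\CO[C@@H](c3ccc(OC)c(OC)c3)C2=C)cc1OC | intermediate
8 | (2S,3S,4E)-4-(3,4-dimethoxybenzylidene)-2-(3,4-dimethoxyphenyl)-3-(hydroxymethyl)tetrahydrofuran-3-ol | OC[C@@]1(O)/C(=C/c2ccc(OC)c(OC)c2)CO[C@H]1c1ccc(OC)c(OC)c1 | intermediate
9 | benzylic radical: (3,4-dimethoxyphenyl)[(3S,4S,5S)-5-(3,4-dimethoxyphenyl)-4-hydroxy-4-(hydroxymethyl)tetrahydrofuran-3-yl]methyl radical | OC[C@@]1(O)[C@@H]([CH]c2ccc(OC)c(OC)c2)CO[C@H]1c1ccc(OC)c(OC)c1 | intermediate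
10 | benzylic cation: the corresponding (3,4-dimethoxyphenyl)(tetrahydrofuran-3-yl)methylium ion | OC[C@@]1(O)[C@@H]([CH+]c2ccc(OC)c(OC)c2)CO[C@H]1c1ccc(OC)c(OC)c1 | intermediate
11 | (1S,2S,5R,6S)-2,6-bis(3,4-dimethoxyphenyl)-3,7-dioxabicyclo[3.3.0]octan-1-ol (cis-fused; 2-aryl trans to the 1-hydroxyl, 6-aryl cis to H-5) | COc1ccc([C@H]2OC[C@@]3(O)[C@@H]2CO[C@H]3c2ccc(OC)c(OC)c2)cc1OC | target

**Count and risks**

Total steps: 6. Longest linear sequence: 5 (steps 2, 3, 4, 5, 6, or equally 1, 3, 4, 5, 6).

Step 6 is the first risk. The benzylic radical may be reduced to the benzyl compound before it is oxidised, or the cation may lose a proton and not be intercepted by the hydroxyl. The fallback sets out from 8 and closes ring B in two operations. Mukaiyama hydration (Mn(dpm)3, PhSiH3, O2, i-PrOH, 0 °C; then PPh3) traps the same radical with oxygen and should give (2S,3S,4R)-2-(3,4-dimethoxyphenyl)-4-[(3,4-dimethoxyphenyl)(hydroxy)methyl]-3-(hydroxymethyl)tetrahydrofuran-3-ol F1 as a mixture at the new carbinol carbon. This secondary para-alkoxybenzylic alcohol should ionise under catalytic PPTS in CH2Cl2 far more readily than the C2 ether, and the resulting cation is captured by the C8 hydroxyl with the aryl group exo, which comes back to the route at 11.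

Step 4 is the second risk. Hydridopalladium may move the exocyclic double bonds into the ring (aromatisation to a furan), the planar s-cis diene may dimerise, or zerovalent palladium may ionise the allylic benzylic ether. The fallback sets out from 5 and closes ring A by a Heck reaction instead.
- Purchased (E)-3,4-dimethoxycinnamaldehyde is iodinated (I2, DMAP, K2CO3, THF/H2O) to (2Z)-3-(3,4-dimethoxyphenyl)-2-iodoprop-2-enal F2.
- Luche reduction (NaBH4, CeCl3·7H2O, MeOH, 0 °C) gives (2Z)-3-(3,4-dimethoxyphenyl)-2-iodoprop-2-en-1-ol F3.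
- The iridium etherification of step 3 with 5 and F3 gives 4-[(1Z)-3-{[(1R)-1-(3,4-dimethoxyphenyl)prop-2-en-1-yl]oxy}-2-iodoprop-1-en-1-yl]-1,2-dimethoxybenzene F4.
- An intramolecular 5-exo-trig Heck reaction (Pd(OAc)2, PPh3, Ag2CO3, MeCN, 60 °C) should give (2S,4E)-4-(3,4-dimethoxybenzylidene)-2-(3,4-dimethoxyphenyl)-3-methylenetetrahydrofuran F5. The silver salt removes hydridopalladium, and the inward-pointing aryl group twists the diene, which should slow dimerisation.
- Dihydroxylation as in step 5 gives (2S,3S,4Z)-4-(3,4-dimethoxybenzylidene)-2-(3,4-dimethoxyphenyl)-3-(hydroxymethyl)tetrahydrofuran-3-ol F6.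
- The conditions of step 6 erase the alkene geometry, so the fallback comes back to the route at 11.

Step 5 is the third risk. Osmylation may occur at the electron-rich styrenyl double bond or at both double bonds. The fallback sets out from 5 and brings the second aryl group in only after the diol is in place.
- The etherification of step 3 with purchased 3-(trimethylsilyl)prop-2-yn-1-ol gives {3-[(1R)-1-(3,4-dimethoxyphenyl)prop-2-en-1-yloxy]prop-1-yn-1-yl}trimethylsilane F7.
- Cycloisomerisation as in step 4 gives (2S,4Z)-2-(3,4-dimethoxyphenyl)-3-methylene-4-[(trimethylsilyl)methylene]tetrahydrofuran F8, whose vinylsilane is hindered and less electron-rich.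
- Dihydroxylation of the methylene group (OsO4, NMO) gives (2S,3S,4E)-2-(3,4-dimethoxyphenyl)-3-(hydroxymethyl)-4-[(trimethylsilyl)methylene]tetrahydrofuran-3-ol F9.
- Iododesilylation with retention (NIS, MeCN, 0 °C) gives (2S,3S,4E)-2-(3,4-dimethoxyphenyl)-3-(hydroxymethyl)-4-(iodomethylene)tetrahydrofuran-3-ol F10.
- Suzuki–Miyaura coupling with (3,4-dimethoxyphenyl)boronic acid (Pd(PPh3)4, K2CO3, dioxane/H2O, 60 °C) comes back to the route at 8.

**Further compounds**

F1 | step 6 | (2S,3S,4R)-2-(3,4-dimethoxyphenyl)-4-[(3,4-dimethoxyphenyl)(hydroxy)methyl]-3-(hydroxymethyl)tetrahydrofuran-3-ol (mixture at the benzylic carbinol carbon) | OC[C@@]1(O)[C@@H](C(O)c2ccc(OC)c(OC)c2)CO[C@H]1c1ccc(OC)c(OC)c1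
F2 | step 4 | (2Z)-3-(3,4-dimethoxyphenyl)-2-iodoprop-2-enal | COc1ccc(/C=C(\I)C=O)cc1OC
F3 | step 4 | (2Z)-3-(3,4-dimethoxyphenyl)-2-iodoprop-2-en-1-ol | COc1ccc(/C=C(\I)CO)cc1OC
F4 | step 4 | 4-[(1Z)-3-{[(1R)-1-(3,4-dimethoxyphenyl)prop-2-en-1-yl]oxy}-2-iodoprop-1-en-1-yl]-1,2-dimethoxybenzene | COc1ccc(/C=C(\I)CO[C@H](C=C)c2ccc(OC)c(OC)c2)cc1OC
F5 | step 4 | (2S,4E)-4-(3,4-dimethoxybenzylidene)-2-(3,4-dimethoxyphenyl)-3-methylenetetrahydrofuran | COc1ccc(/C=C2/CO[C@@H](c3ccc(OC)c(OC)c3)C2=C)cc1OC
F6 | step 4 | (2S,3S,4Z)-4-(3,4-dimethoxybenzylidene)-2-(3,4-dimethoxyphenyl)-3-(hydroxymethyl)tetrahydrofuran-3-ol | OC[C@@]1(O)/C(=C\c2ccc(OC)c(OC)c2)CO[C@H]1c1ccc(OC)c(OC)c1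
F7 | step 5 | {3-[(1R)-1-(3,4-dimethoxyphenyl)prop-2-en-1-yloxy]prop-1-yn-1-yl}trimethylsilane | C[Si](C)(C)C#CCO[C@H](C=C)c1ccc(OC)c(OC)c1
F8 | step 5 | (2S,4Z)-2-(3,4-dimethoxyphenyl)-3-methylene-4-[(trimethylsilyl)methylene]tetrahydrofuran | C[Si](C)(C)/C=C1\CO[C@@H](c2ccc(OC)c(OC)c2)C1=C
F9 | step 5 | (2S,3S,4E)-2-(3,4-dimethoxyphenyl)-3-(hydroxymethyl)-4-[(trimethylsilyl)methylene]tetrahydrofuran-3-ol | OC[C@@]1(O)/C(=C/[Si](C)(C)C)CO[C@H]1c1ccc(OC)c(OC)c1
F10 | step 5 | (2S,3S,4E)-2-(3,4-dimethoxyphenyl)-3-(hydroxymethyl)-4-(iodomethylene)tetrahydrofuran-3-ol | OC[C@@]1(O)/C(=C/I)CO[C@H]1c1ccc(OC)c(OC)c1
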